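Start from 3.2, the equilibrium constant of the first step times the Q charged: it tells how Q.J can stand against J in this flask.

    Q + J ⇌ Q.J (K1 = 53 /M, k1 = 9.1 /M/s)
    D + Q.J ⇌ D.Q.J (K2 = 31 /M, k2 = 9.0 /M/s)
    D.Q.J ⇌ J + L (K3 = 0.12 M, k3 = 1.8 /s)
    D ⇌ G (K4 = 2.4, k4 = 0.36 /s)

Q 0.060 M; D 0.0600 M; J 6.6 mM

- what is bound to the catalyst counts as converted
- charge of Q (flask): 0.060 M

- the form that holds most of the catalyst when 50% of the Q are converted (Q.J / J / D.Q.J)
- its share of the catalyst then

Carry one number, the crossing 31.4%: the fraction of the Q charge left at which the first step, in balance, puts as much catalyst in Q.J as in J. Above it, that balance favours Q.J.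

Now find the free D. A D goes to G at 0.36 /s, and it meets Q.J at no more than 0.0594 /s, which is slower, so put D in balance with G. Take the D used as equal to the Q converted, at half of the Q. That counts the Q sitting in Q.J as D used, at most 11.0% of the Q charged, so this free D errs low.

Way one, balance:

free D = 14.7% of its charge

Q.J per J = Q left / crossing = 1.59

D.Q.J per Q.J = 0.274

share of Q.J = 52.6%, share of J = 33.1%

Way two, waits: give each form one over its forward rate, and its share is its wait in the whole round.

J 3.66 s, Q.J 12.6 s, D.Q.J 0.556 s

share of Q.J = 74.9%

Both ways name Q.J, but they part on the share, so find the one that cheats. A Q.J falls back to Q + J at 0.172 /s and goes ahead at 0.0794 /s, so more of it turns back than goes on. The waits count each visit as a step forward, so drop them. Way one is rough too, since a Q.J turns back about twice as often as it goes on, but commit to 52.6% for Q.J, the resting state.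

The forecast gives Q.J at 52%, with J at 39% and D.Q.J at 9%, and it starts from this: “D equilibrates quickly with G”. Its J stands above my 33.1%.

The simulation reaches that conversion after 96.9 s and gives Q.J at 51.7%, J at 38.9% and D.Q.J at 9.38%, so J stands above my figure.

In this flask at 40.0 s, D + Q.J and D.Q.J relax with a half-life of 1.59 s by the second step alone, both ways together, while the slowest mode of the whole flask has a half-life of 45.5 s, much longer. After 400 s the flask still has 37.6% of its Q left, above the crossing of 31.4%, and Q.J holds 48.3% of the catalyst against 40.4% for J.

The constants used here are assumed; the result is computed.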